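**Retrosynthetic overview**

1. Target 25 ⇐ acetylation of 6β-alcohol 24 ⇐ α-face hydride reduction of 6-ketone 23 ⇐ oxidative deformylation of 6α-formyl decalin 22.
2. Key disconnection: bonds C5–C10 and C6–C7 of 22, made by an amine-catalysed enantioselective type 1 intramolecular Diels–Alder reaction of the acyclic, achiral trienal 19, which sets C5, C6 and C10 at once.
3. Enabling feature: ring B is a cyclohexene whose C8=C9 double bond lies between C7 and C10 (diene C7=C8–C9=C10), C5–C6 is the dienophile pair, and the ring-fusion atoms C5 and C10 are bridged by the four-carbon chain C1–C4 of ring A, which acts as the tether; the C6 oxygen marks the position of the activating formyl group.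
4. Trienal 19 ⇐ Wittig and acetal hydrolysis ⇐ Negishi coupling (C12–C13) with 4-bromofuran-2(5H)-one ⇐ Suzuki coupling (C8–C9) ⇐ iron-catalysed methylmagnesiation and iodination of alkynol 8 (fixes the (E)-tetrasubstituted C9=C10 bond) ⇐ alkylation of but-3-yn-1-ol with iodide 5 ⇐ 2,2-dimethylpent-4-enal.
5. Ring order: the butenolide ring is bought intact (14) and never opened; rings B and A are closed together in step 11, ring A by the C5–C10 bond, and no ring is formed afterwards.

Key step: step 11

Remark: labdane numbering is used throughout (ring A = C1–C5 and C10; ring B = C5–C10; side chain C11–C16; C6 carries the oxygen); starting materials 1, 6, 11, 14 and 18 are taken as commercial.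

**Route**

Step 1
Reactants: 1 aldehyde 2,2-dimethylpent-4-enal
Product: 2 acetal 5,5-dimethoxy-4,4-dimethylpent-1-ene
Conditions: HC(OMe)3, MeOH, TsOH·H2O (cat.), rt
Reagents that add atoms: trimethyl orthoformate, COC(OC)OC
Why: Acid-catalysed acetalisation with the orthoformate as water scavenger should mask the neopentyl aldehyde (future C5) as a dimethyl acetal that is stable to bases and organometallics and is cleaved later under very mild acid.

Step 2
Reactants: 2 acetal 5,5-dimethoxy-4,4-dimethylpent-1-ene
Product: 4 alcohol 5,5-dimethoxy-4,4-dimethylpentan-1-ol, via B-alkyl-9-BBN adduct 3 (not isolated)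
Conditions: 9-BBN, THF, 0 °C → rt; then NaOH, H2O2, H2O, 0 °C → rt
Reagents that add atoms: 9-borabicyclo[3.3.1]nonane, B1C2CCCC1CCC2 (boron and bicycle of intermediate 3 only); hydrogen peroxide, OO (the hydroxyl oxygen)
Why: Anti-Markovnikov hydroboration of the monosubstituted alkene followed by alkaline peroxide oxidation should give the primary alcohol (future C1), the acetal being inert to both stages.

Step 3
Reactants: 4 alcohol 5,5-dimethoxy-4,4-dimethylpentan-1-ol
Product: 5 iodide 5-iodo-1,1-dimethoxy-2,2-dimethylpentane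
Conditions: I2, PPh3, imidazole, CH2Cl2, 0 °C
Reagents that add atoms: iodine, II
Why: Appel-type iodination should convert the primary alcohol into the iodide by SN2 displacement of the alkoxyphosphonium ion, the imidazole buffer protecting the acetal.

Step 4
Reactants: 5 iodide 5-iodo-1,1-dimethoxy-2,2-dimethylpentane; 6 but-3-yn-1-ol
Product: 8 alkynol 9,9-dimethoxy-8,8-dimethylnon-3-yn-1-ol, via dilithium alkynolate 7 (not isolated)
Conditions: 6, n-BuLi (2.1 equiv), THF/DMPU, −78 → 0 °C; then 5, 0 °C → rt
Reagents that add atoms: n-butyllithium, [Li]CCCC (lithium of intermediate 7 only)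
Why: Double deprotonation of the alkynol gives an alkoxide–acetylide dianion whose carbon terminus should be alkylated by the unhindered primary iodide (acetylide SN2 alkylation), forming the C1–C10 bond.

Step 5
Reactants: 8 alkynol 9,9-dimethoxy-8,8-dimethylnon-3-yn-1-ol
Product: 10 alkenyl iodide (3E)-3-iodo-9,9-dimethoxy-4,8,8-trimethylnon-3-en-1-ol, via alkenylmagnesium bromide 9 (not isolated)
Conditions: MeMgBr (5 equiv), Fe(acac)3 (20 mol%), THF, −78 → 0 °C; then I2, THF, −78 °C → rt
Reagents that add atoms: methylmagnesium bromide, C[Mg]Br (the C10 methyl group; magnesium and bromine of intermediate 9 only); iodine, II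
Why: Alkoxide-directed, iron-catalysed syn-carbomagnesiation of the homopropargylic alcohol should deliver the methyl group to the distal alkyne carbon (C10) and magnesium to the proximal one (C9) through a five-membered chelate, and iodinolysis with retention fixes the tetrasubstituted alkene with methyl and iodine cis.

Step 6
Reactants: 10 alkenyl iodide (3E)-3-iodo-9,9-dimethoxy-4,8,8-trimethylnon-3-en-1-ol; 11 boronate 4,4,5,5-tetramethyl-2-(prop-1-en-2-yl)-1,3,2-dioxaborolane
Product: 12 dienol (3E)-9,9-dimethoxy-4,8,8-trimethyl-3-(prop-1-en-2-yl)non-3-en-1-ol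
Conditions: Pd(dppf)Cl2 (5 mol%), K3PO4, THF/H2O, 60 °C
Reagents that add atoms: none
Why: Suzuki–Miyaura coupling proceeds with retention of alkene geometry and should give the 2,3-disubstituted diene whose C10 terminus carries the chain trans and the methyl cis to C8; the free hydroxyl and the acetal are tolerated.

Step 7
Reactants: 12 dienol (3E)-9,9-dimethoxy-4,8,8-trimethyl-3-(prop-1-en-2-yl)non-3-en-1-ol
Product: 13 dienyl iodide (6E)-9-iodo-1,1-dimethoxy-2,2,6-trimethyl-7-(prop-1-en-2-yl)non-6-ene
Conditions: PPh3, I2, imidazole (reagent pre-formed), CH2Cl2, 0 °C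
Reagents that add atoms: iodine, II
Why: Appel-type iodination of the primary homoallylic alcohol with the pre-formed, buffered phosphonium reagent should leave the electron-rich diene and the acetal untouched.

Step 8
Reactants: 13 dienyl iodide (6E)-9-iodo-1,1-dimethoxy-2,2,6-trimethyl-7-(prop-1-en-2-yl)non-6-ene; 14 4-bromofuran-2(5H)-one
Product: 16 butenolide 4-[(3E)-9,9-dimethoxy-4,8,8-trimethyl-3-(prop-1-en-2-yl)non-3-en-1-yl]furan-2(5H)-one, via alkylzinc iodide 15 (not isolated)
Conditions: Zn dust, LiCl, THF, 40 °C; then 14, Pd(PPh3)4 (5 mol%), THF, rt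
Reagents that add atoms: zinc, [Zn] (zinc of intermediate 15 only)
Why: LiCl-promoted zinc insertion into the primary iodide gives a tolerant alkylzinc iodide that should undergo Negishi sp3–sp2 coupling with the β-bromo butenolide (C12–C13 bond), so the butenolide ring enters intact.

Step 9
Reactants: 16 butenolide 4-[(3E)-9,9-dimethoxy-4,8,8-trimethyl-3-(prop-1-en-2-yl)non-3-en-1-yl]furan-2(5H)-one
Product: 17 aldehyde (6E)-2,2,6-trimethyl-9-(5-oxo-2,5-dihydrofuran-3-yl)-7-(prop-1-en-2-yl)non-6-enal
Conditions: TsOH·H2O (10 mol%), acetone/H2O, rt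
Reagents that add atoms: water, O
Why: Mild acid-catalysed hydrolysis of the dimethyl acetal in wet acetone should release the C5 aldehyde without touching the butenolide or the diene.

Step 10
Reactants: 17 aldehyde (6E)-2,2,6-trimethyl-9-(5-oxo-2,5-dihydrofuran-3-yl)-7-(prop-1-en-2-yl)non-6-enal; 18 ylide (triphenylphosphoranylidene)acetaldehyde
Product: 19 trienal (2E,8E)-4,4,8-trimethyl-11-(5-oxo-2,5-dihydrofuran-3-yl)-9-(prop-1-en-2-yl)undeca-2,8-dienal
Conditions: PhCO2H (cat.), toluene, 65 °C
Reagents that add atoms: none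
Why: Wittig olefination with the stabilised, non-basic formylmethylene ylide should give the (E)-enal (C5=C6) selectively while sparing the butenolide, and the moderate temperature keeps uncatalysed cycloaddition of the product low.

Step 11
Reactants: 19 trienal (2E,8E)-4,4,8-trimethyl-11-(5-oxo-2,5-dihydrofuran-3-yl)-9-(prop-1-en-2-yl)undeca-2,8-dienal
Product: 22 aldehyde 6α-formyllabda-8,13-dien-15,16-olide (5S,6S,10S; trans-fused), via trienal iminium triflate 20 (not isolated), via cycloadduct iminium triflate 21 (not isolated)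
Conditions: (2S,5S)-5-benzyl-2-tert-butyl-3-methylimidazolidin-4-one·TfOH (20 mol%), MeCN/H2O (98:2), 5 °C → rt
Reagents that add atoms: (2S,5S)-5-benzyl-2-tert-butyl-3-methylimidazolidin-4-one trifluoromethanesulfonate, CN1C(=O)[C@H](Cc2ccccc2)N[C@@H]1C(C)(C)C.OS(=O)(=O)C(F)(F)F (atoms appear only in intermediates 20 and 21); water, O (the aldehyde oxygen of 22 after iminium hydrolysis)
Why: The enal condenses reversibly with the chiral ammonium salt to the (E)-iminium ion 20, whose LUMO-lowered C5=C6 bond should undergo an endo-selective, asynchronous [4+2] cycloaddition with the tethered C7=C8–C9=C10 diene (C5–C10 bond leading, the developing positive charge held by the substituted C7–C8–C9 allyl unit), and hydrolysis of iminium 21 returns the catalyst and aldehyde 22. The closest known reaction type is the imidazolidinone-catalysed enantioselective type 1 intramolecular Diels–Alder reaction of 2,7,9-decatrienals to trans-fused decalin carbaldehydes. Ring B is closed as the new cyclohexene by the suprafacial [4+2] union (bonds C5–C10 and C6–C7), and ring A is closed in the same event by the C5–C10 bond, the tether C1–C4 folding chair-like and lying anti (exo) on the dienophile. C5 is set by the catalyst, whose benzyl group shields one face of the s-trans (E)-iminium so that the diene adds to the opposite face; C10 follows from the endo transition state combined with the (E)-C9=C10 geometry fixed in step 5 (chain outside, methyl inside), which places the C10 methyl anti to C5–H (trans fusion); C6 (formyl cis to C5–H) follows from the (E)-enal geometry and is erased in step 12. The step needs trans over cis fusion, one enantioface and activation of a single π-bond: the endo preference of the iminium and the bulk of the C4 quaternary centre (which would sit under the diene in the cis-fused mode) favour trans, the C4 gem-dimethyl group (Thorpe–Ingold effect) and the allylic strain between the C8 and C10 methyl groups (which destabilises the s-trans diene conformer) pre-organise the triene, and only the aldehyde can form an iminium ion, so the butenolide stays a spectator.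

Step 12
Reactants: 22 aldehyde 6α-formyllabda-8,13-dien-15,16-olide
Product: 23 ketone 6-oxolabda-8,13-dien-15,16-olide (5S,10S)
Conditions: Cu(OAc)2 (10 mol%), 2,2′-bipyridine (10 mol%), DABCO, O2 (1 atm), DMF, 35 °C
Reagents that add atoms: dioxygen, O=O
Why: Copper-catalysed aerobic oxidative deformylation (amine-promoted enolisation of the α-branched aldehyde, oxygenation at C6 and fragmentation of the α-hydroperoxy aldehyde) should give the C6 ketone and formic acid, with the now epimerisable C5 resting in the more stable trans-fused form.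

Step 13
Reactants: 23 ketone 6-oxolabda-8,13-dien-15,16-olide
Product: 24 alcohol 6β-hydroxylabda-8,13-dien-15,16-olide (5S,6R,10S)
Conditions: NaBH4, CeCl3·7H2O, MeOH, −40 → 0 °C
Reagents that add atoms: none
Why: In this Luche-type reduction hydride should attack C6 from the α face, anti to the axial C10 and C4 β-methyl groups that block the β face, giving the axial 6β-alcohol under substrate control, while the cold, weakly basic medium avoids conjugation of the β,γ-unsaturated ketone and spares the butenolide.

Step 14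
Reactants: 24 alcohol 6β-hydroxylabda-8,13-dien-15,16-olide
Product: 25 target 6β-acetoxylabda-8,13-dien-15,16-olide, (1R,4aS,8aS)-3,4a,8,8-tetramethyl-4-[2-(5-oxo-2,5-dihydrofuran-3-yl)ethyl]-1,2,4a,5,6,7,8,8a-octahydronaphthalen-1-yl acetate
Conditions: Ac2O, DMAP, Et3N, CH2Cl2, rt
Reagents that add atoms: acetic anhydride, CC(=O)OC(C)=O
Why: DMAP-catalysed acylation (nucleophilic catalysis through the N-acetylpyridinium ion) should esterify the hindered axial alcohol with retention at C6, giving the target.

**Compound list**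

1 | 2,2-dimethylpent-4-enal | C=CCC(C)(C)C=O | starting material
2 | 5,5-dimethoxy-4,4-dimethylpent-1-ene | C=CCC(C)(C)C(OC)OC | intermediate
3 | 9-(5,5-dimethoxy-4,4-dimethylpentyl)-9-borabicyclo[3.3.1]nonane | COC(OC)C(C)(C)CCCB1C2CCCC1CCC2 | intermediate (not isolated)
4 | 5,5-dimethoxy-4,4-dimethylpentan-1-ol | OCCCC(C)(C)C(OC)OC | intermediate
5 | 5-iodo-1,1-dimethoxy-2,2-dimethylpentane | ICCCC(C)(C)C(OC)OC | intermediate
6 | but-3-yn-1-ol | C#CCCO | starting material
7 | lithium 4-lithiobut-3-yn-1-olate | [Li]C#CCCO[Li] | intermediate (not isolated)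
8 | 9,9-dimethoxy-8,8-dimethylnon-3-yn-1-ol | OCCC#CCCCC(C)(C)C(OC)OC | intermediate
9 | bromomagnesium (3E)-3-(bromomagnesio)-9,9-dimethoxy-4,8,8-trimethylnon-3-en-1-olate (Mg and C4 methyl cis) | Br[Mg]OCCC(/[Mg]Br)=C(/C)CCCC(C)(C)C(OC)OC | intermediate (not isolated)
10 | (3E)-3-iodo-9,9-dimethoxy-4,8,8-trimethylnon-3-en-1-ol | OCCC(/I)=C(/C)CCCC(C)(C)C(OC)OC | intermediate
11 | 4,4,5,5-tetramethyl-2-(prop-1-en-2-yl)-1,3,2-dioxaborolane | CC(=C)B1OC(C)(C)C(C)(C)O1 | starting material
12 | (3E)-9,9-dimethoxy-4,8,8-trimethyl-3-(prop-1-en-2-yl)non-3-en-1-ol | OCCC(/C(C)=C)=C(/C)CCCC(C)(C)C(OC)OC | intermediate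
13 | (6E)-9-iodo-1,1-dimethoxy-2,2,6-trimethyl-7-(prop-1-en-2-yl)non-6-ene | ICCC(/C(C)=C)=C(/C)CCCC(C)(C)C(OC)OC | intermediate
14 | 4-bromofuran-2(5H)-one | O=C1C=C(Br)CO1 | starting material
15 | [(3E)-9,9-dimethoxy-4,8,8-trimethyl-3-(prop-1-en-2-yl)non-3-en-1-yl]zinc iodide | I[Zn]CCC(/C(C)=C)=C(/C)CCCC(C)(C)C(OC)OC | intermediate (not isolated)
16 | 4-[(3E)-9,9-dimethoxy-4,8,8-trimethyl-3-(prop-1-en-2-yl)non-3-en-1-yl]furan-2(5H)-one | O=C1OCC(CCC(/C(C)=C)=C(/C)CCCC(C)(C)C(OC)OC)=C1 | intermediate
17 | (6E)-2,2,6-trimethyl-9-(5-oxo-2,5-dihydrofuran-3-yl)-7-(prop-1-en-2-yl)non-6-enal | O=C1OCC(CCC(/C(C)=C)=C(/C)CCCC(C)(C)C=O)=C1 | intermediate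
18 | (triphenylphosphoranylidene)acetaldehyde | O=CC=P(c1ccccc1)(c1ccccc1)c1ccccc1 | starting material
19 | (2E,8E)-4,4,8-trimethyl-11-(5-oxo-2,5-dihydrofuran-3-yl)-9-(prop-1-en-2-yl)undeca-2,8-dienal | O=C1OCC(CCC(/C(C)=C)=C(/C)CCCC(C)(C)/C=C/C=O)=C1 | intermediate
20 | (E)-iminium triflate of trienal 19 with the (2S,5S)-imidazolidinone (enal chain syn to the benzyl-bearing carbon) | CN1C(=O)[C@H](Cc2ccccc2)/[N+](=C\C=C\C(C)(C)CCC/C(C)=C(\CCC2=CC(=O)OC2)C(C)=C)[C@@H]1C(C)(C)C.[O-]S(=O)(=O)C(F)(F)F | intermediate (not isolated)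
21 | iminium triflate of aldehyde 22 with the (2S,5S)-imidazolidinone | CN1C(=O)[C@H](Cc2ccccc2)[N+](=C[C@H]2CC(C)=C(CCC3=CC(=O)OC3)[C@@]3(C)CCCC(C)(C)[C@H]23)[C@@H]1C(C)(C)C.[O-]S(=O)(=O)C(F)(F)F | intermediate (not isolated)
22 | 6α-formyllabda-8,13-dien-15,16-olide, (1S,4aS,8aS)-3,4a,8,8-tetramethyl-4-[2-(5-oxo-2,5-dihydrofuran-3-yl)ethyl]-1,2,4a,5,6,7,8,8a-octahydronaphthalene-1-carbaldehyde | O=C[C@H]1CC(C)=C(CCC2=CC(=O)OC2)[C@@]2(C)CCCC(C)(C)[C@H]12 | intermediate
23 | 6-oxolabda-8,13-dien-15,16-olide, (4aS,8aS)-3,4a,8,8-tetramethyl-4-[2-(5-oxo-2,5-dihydrofuran-3-yl)ethyl]-4a,5,6,7,8,8a-hexahydronaphthalen-1(2H)-one | O=C1CC(C)=C(CCC2=CC(=O)OC2)[C@@]2(C)CCCC(C)(C)[C@H]12 | intermediate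
24 | 6β-hydroxylabda-8,13-dien-15,16-olide, 4-{2-[(4R,4aS,8aS)-4-hydroxy-2,5,5,8a-tetramethyl-3,4,4a,5,6,7,8,8a-octahydronaphthalen-1-yl]ethyl}furan-2(5H)-one | O[C@@H]1CC(C)=C(CCC2=CC(=O)OC2)[C@@]2(C)CCCC(C)(C)[C@H]12 | intermediate
25 | 6β-acetoxylabda-8,13-dien-15,16-olide, (1R,4aS,8aS)-3,4a,8,8-tetramethyl-4-[2-(5-oxo-2,5-dihydrofuran-3-yl)ethyl]-1,2,4a,5,6,7,8,8a-octahydronaphthalen-1-yl acetate | CC(=O)O[C@@H]1CC(C)=C(CCC2=CC(=O)OC2)[C@@]2(C)CCCC(C)(C)[C@H]12 | target

**Step count and risks**

Total step count: 14. Longest linear sequence: 14 steps (1 → 25); 6, 11, 14 and 18 are purchased and enter in steps 4, 6, 8 and 10.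

Steps most likely to fail:

1. Step 11. The congested C10 diene terminus (it becomes a quaternary centre next to the C4 quaternary centre) may react too slowly with the iminium-activated dienophile at ambient temperature. Forcing the reaction would invite stepwise cyclisation with proton loss and erosion of the trans and enantiofacial selectivity. Fallback: setting out from aldehyde 17, a Horner–Wadsworth–Emmons reaction with (4S)-4-benzyl-3-[(diethoxyphosphoryl)acetyl]-1,3-oxazolidin-2-one (LiCl, i-Pr2NEt, MeCN, rt) would give the (E)-configured N-enoyl oxazolidinone trienimide F1. Its Me2AlCl chelate (2.5 equiv, CH2Cl2, −30 °C) is a much stronger dienophile than the iminium ion and should cyclise through the same endo, tether-anti transition state to the trans-fused 6α-acyl cycloadduct F2. By the chelate model the auxiliary benzyl group shields the same dienophile face as the catalyst does in step 11. LiSEt (THF, 0 °C) would then transfer the acyl group to sulfur, giving the S-ethyl thioester F3 and freeing the auxiliary, and Fukuyama reduction (Et3SiH, Pd/C, acetone, rt) would bring the route back at aldehyde 22.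

2. Step 12. Under the basic aerobic conditions the C8=C9 double bond of the β,γ-unsaturated ketone may migrate into conjugation, and the doubly activated C7 position may be over-oxidised. Fallback: setting out from aldehyde 22, condensation with piperidine (4 Å molecular sieves, benzene, rt) would give the piperidine enamine F4. Periodate cleavage of its electron-rich exocyclic C=C bond (NaIO4, THF/H2O, 0 °C) would then give the ketone and piperidine-1-carbaldehyde without a basic oxygenation stage, bringing the route back at ketone 23.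

3. Step 10. Olefination of the neopentyl aldehyde may be sluggish, and prolonged heating would allow a second homologation of the product and premature, racemic thermal cycloaddition of the trienal. Fallback: setting out from aldehyde 17, a Horner–Wadsworth–Emmons reaction under LiCl/i-Pr2NEt conditions with diethyl {2-[methoxy(methyl)amino]-2-oxoethyl}phosphonate (MeCN, rt) would give the (E)-N-methoxy-N-methyl enamide F5. Chemoselective amide reduction with Cp2Zr(H)Cl (THF, rt), which leaves lactones untouched, would then give the enal at room temperature, bringing the route back at trienal 19.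

**Further compounds**

F1 | step 11 | (4S)-4-benzyl-3-[(2E,8E)-4,4,8-trimethyl-11-(5-oxo-2,5-dihydrofuran-3-yl)-9-(prop-1-en-2-yl)undeca-2,8-dienoyl]-1,3-oxazolidin-2-one | O=C1OC[C@H](Cc2ccccc2)N1C(=O)/C=C/C(C)(C)CCC/C(C)=C(\CCC1=CC(=O)OC1)C(C)=C
F2 | step 11 | (4S)-4-benzyl-3-{[(1S,4aS,8aS)-3,4a,8,8-tetramethyl-4-[2-(5-oxo-2,5-dihydrofuran-3-yl)ethyl]-1,2,4a,5,6,7,8,8a-octahydronaphthalen-1-yl]carbonyl}-1,3-oxazolidin-2-one | O=C1OC[C@H](Cc2ccccc2)N1C(=O)[C@H]1CC(C)=C(CCC2=CC(=O)OC2)[C@@]2(C)CCCC(C)(C)[C@H]12
F3 | step 11 | S-ethyl (1S,4aS,8aS)-3,4a,8,8-tetramethyl-4-[2-(5-oxo-2,5-dihydrofuran-3-yl)ethyl]-1,2,4a,5,6,7,8,8a-octahydronaphthalene-1-carbothioate | CCSC(=O)[C@H]1CC(C)=C(CCC2=CC(=O)OC2)[C@@]2(C)CCCC(C)(C)[C@H]12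
F4 | step 12 | piperidine enamine of aldehyde 22, 6-(piperidin-1-ylmethylidene)labda-8,13-dien-15,16-olide (5α-H, 10β-methyl) | C1CCN(CC1)C=C1CC(C)=C(CCC2=CC(=O)OC2)[C@@]2(C)CCCC(C)(C)[C@H]12
F5 | step 10 | (2E,8E)-N-methoxy-N,4,4,8-tetramethyl-11-(5-oxo-2,5-dihydrofuran-3-yl)-9-(prop-1-en-2-yl)undeca-2,8-dienamide | CON(C)C(=O)/C=C/C(C)(C)CCC/C(C)=C(\CCC1=CC(=O)OC1)C(C)=C
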